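**Retrosynthetic overview**
- The two CH2–OMe bonds come last: double O‑methylation of the all‑trans diol, itself from LiAlH4 opening of a trans‑fused aryltetralin lactone.
- The carbocyclic ring B is closed last, by aldol addition of a β‑veratryl‑γ‑butyrolactone to veratraldehyde and Friedel–Crafts alkylation; both aromatic rings are bought.
- Key disconnection: the ring C–O bond of that lactone, made by an enantioselective Baeyer–Villiger oxygen insertion into a prochiral 3‑substituted cyclobutanone. This sets the only catalyst‑controlled stereocenter; C2 and C1 are relayed from it.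
- Ring order: sacrificial cyclobutanone ([2+2] on methyl eugenol), then γ‑lactone (C–O), then tetralin ring B.

Assumption 1: the SMILES is read as (1R,2S,3S)-1-(3,4-dimethoxyphenyl)-6,7-dimethoxy-2,3-bis(methoxymethyl)-1,2,3,4-tetrahydronaphthalene (all‑trans); tetralin numbering is used for C1, C2, C3.
Assumption 2: whichever antipode of the new catalyst in step 3 gives the S lactone is used.

**Step 1**
Reactants: 1 4-allyl-1,2-dimethoxybenzene (methyl eugenol)
Product: 2 rac-2,2-dichloro-3-(3,4-dimethoxybenzyl)cyclobutan-1-one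
Conditions: Cl3CCOCl, Zn/Cu couple, POCl3, Et2O, 35 °C
Reagents that add atoms: trichloroacetyl chloride, ClC(Cl)(Cl)C(Cl)=O
Why: Dichloroketene made in situ undergoes a thermal ketene–alkene [2+2] cycloaddition in which the carbonyl carbon bonds to the terminal CH2, giving the 2,2-dichloro-3-substituted cyclobutanone as a racemate whose stereocenter disappears in step 2.

**Step 2**
Reactants: 2 rac-2,2-dichloro-3-(3,4-dimethoxybenzyl)cyclobutan-1-one
Product: 3 3-(3,4-dimethoxybenzyl)cyclobutan-1-one
Conditions: Zn dust, AcOH, 60 °C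
Reagents that add atoms: none
Why: Reductive dehalogenation of the α,α-dichloro ketone by zinc in acetic acid removes both chlorines and leaves an achiral, prochiral cyclobutanone with two enantiotopic α-CH2 groups.

**Step 3**
Reactants: 3 3-(3,4-dimethoxybenzyl)cyclobutan-1-one
Product: 5 (S)-4-(3,4-dimethoxybenzyl)dihydrofuran-2(3H)-one, via Criegee adduct 4 (not isolated)
Conditions: Me3SiOOSiMe3 (1.3 equiv), imidodiphosphorimidate acid (IDPi, its enantiomer chosen for (S)-5, built from two homochiral 3,3′-bis[3,5-bis(trifluoromethyl)phenyl]-BINOL units, N-SO2CF3 on each phosphorus; 2 mol %), toluene, −40 °C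
Reagents that add atoms: bis(trimethylsilyl) peroxide, C[Si](C)(C)OO[Si](C)(C)C
Why: Proposed new method: an asymmetric counteranion-directed, silylium-type Baeyer–Villiger desymmetrisation in which the strong chiral acid is silylated by the peroxide and transfers Me3Si+ to the strained ketone oxygen, Me3SiOOSiMe3 adds to give Criegee adduct 4, and one of the two enantiotopic ring CH2 groups (the one antiperiplanar to the O–O bond inside the confined chiral anion) migrates to oxygen, forming the ring C–O bond, setting C4 as S and releasing (Me3Si)2O; the closest known reactions are the racemic Me3SiOSO2CF3-catalysed Baeyer–Villiger oxidation with Me3SiOOSiMe3 and the chiral phosphoric acid-catalysed desymmetrising Baeyer–Villiger oxidation of 3-substituted cyclobutanones with aqueous H2O2, and the low temperature and absence of free peracid should spare the electron-rich veratryl ring.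

**Step 4**
Reactants: 5 (S)-4-(3,4-dimethoxybenzyl)dihydrofuran-2(3H)-one; 6 3,4-dimethoxybenzaldehyde (veratraldehyde)
Product: 9 (3aS,9R,9aS)-9-(3,4-dimethoxyphenyl)-6,7-dimethoxy-3a,4,9,9a-tetrahydronaphtho[2,3-c]furan-1(3H)-one, via lithium enolate 7 (not isolated), via aldol adduct 8 (not isolated)
Conditions: LiN(SiMe3)2, THF, −78 °C; then 6; then CF3CO2H (excess), CH2Cl2, −78 °C → rt
Reagents that add atoms: none
Why: Aldol addition of enolate 7 occurs anti to the C4 benzyl group (trans-3,4 lactone 8, carbinol epimers irrelevant), and CF3CO2H then ionises the p-alkoxybenzylic alcohol to a cation that the veratryl ring captures para to a methoxy group in a six-ring Friedel–Crafts alkylation with the new aryl group equatorial, so C2 (S) and C1 (R) are relayed from C3 (S) and the trans-fused lactone results.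

**Step 5**
Reactants: 9 (3aS,9R,9aS)-9-(3,4-dimethoxyphenyl)-6,7-dimethoxy-3a,4,9,9a-tetrahydronaphtho[2,3-c]furan-1(3H)-one
Product: 10 [(1R,2S,3S)-1-(3,4-dimethoxyphenyl)-6,7-dimethoxy-1,2,3,4-tetrahydronaphthalene-2,3-diyl]dimethanol
Conditions: LiAlH4, THF, 0 °C → rt; then H2O, aqueous NaOH
Reagents that add atoms: none
Why: Hydride reduction of the lactone (ester reduction) gives the 1,4-diol rapidly, without base-mediated epimerisation at C2 and without touching any stereocenter.

**Step 6**
Reactants: 10 [(1R,2S,3S)-1-(3,4-dimethoxyphenyl)-6,7-dimethoxy-1,2,3,4-tetrahydronaphthalene-2,3-diyl]dimethanol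
Product: 11 phyltetralin, (1R,2S,3S)-1-(3,4-dimethoxyphenyl)-6,7-dimethoxy-2,3-bis(methoxymethyl)-1,2,3,4-tetrahydronaphthalene
Conditions: NaH, CH3I, THF/DMF, 0 °C → rt
Reagents that add atoms: methyl iodide, CI
Why: Double Williamson ether synthesis on the two primary alcohols forms both CH2–OMe bonds; the only other C–H acid, the diarylmethine at C1, is far too weak to react, so no stereocenter is affected.

**Compound list**
1 | 4-allyl-1,2-dimethoxybenzene (methyl eugenol) | C=CCc1ccc(OC)c(OC)c1 | starting material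
2 | rac-2,2-dichloro-3-(3,4-dimethoxybenzyl)cyclobutan-1-one | O=C1CC(Cc2ccc(OC)c(OC)c2)C1(Cl)Cl | intermediate
3 | 3-(3,4-dimethoxybenzyl)cyclobutan-1-one (achiral) | O=C1CC(Cc2ccc(OC)c(OC)c2)C1 | intermediate
4 | Criegee adduct, 3-(3,4-dimethoxybenzyl)-1-(trimethylsilyloxy)-1-(trimethylsilylperoxy)cyclobutane (not isolated) | C[Si](C)(C)OOC1(O[Si](C)(C)C)CC(Cc2ccc(OC)c(OC)c2)C1 | intermediate
5 | (S)-4-(3,4-dimethoxybenzyl)dihydrofuran-2(3H)-one | O=C1C[C@H](Cc2ccc(OC)c(OC)c2)CO1 | intermediate
6 | 3,4-dimethoxybenzaldehyde (veratraldehyde) | COc1ccc(C=O)cc1OC | starting material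
7 | lithium enolate, lithium (S)-4-(3,4-dimethoxybenzyl)-4,5-dihydrofuran-2-olate (not isolated) | [Li+].[O-]C1=C[C@H](Cc2ccc(OC)c(OC)c2)CO1 | intermediate
8 | aldol adduct, (3R,4S)-3-[(3,4-dimethoxyphenyl)(hydroxy)methyl]-4-(3,4-dimethoxybenzyl)dihydrofuran-2(3H)-one, both carbinol epimers (not isolated) | O=C1OC[C@@H](Cc2ccc(OC)c(OC)c2)[C@@H]1C(O)c1ccc(OC)c(OC)c1 | intermediate
9 | (3aS,9R,9aS)-9-(3,4-dimethoxyphenyl)-6,7-dimethoxy-3a,4,9,9a-tetrahydronaphtho[2,3-c]furan-1(3H)-one (trans-fused; 1R,2S,3S in tetralin numbering) | O=C1OC[C@H]2Cc3cc(OC)c(OC)cc3[C@@H](c3ccc(OC)c(OC)c3)[C@H]12 | intermediate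
10 | [(1R,2S,3S)-1-(3,4-dimethoxyphenyl)-6,7-dimethoxy-1,2,3,4-tetrahydronaphthalene-2,3-diyl]dimethanol | OC[C@H]1Cc2cc(OC)c(OC)cc2[C@@H](c2ccc(OC)c(OC)c2)[C@@H]1CO | intermediate
11 | phyltetralin, (1R,2S,3S)-1-(3,4-dimethoxyphenyl)-6,7-dimethoxy-2,3-bis(methoxymethyl)-1,2,3,4-tetrahydronaphthalene | COC[C@H]1Cc2cc(OC)c(OC)cc2[C@@H](c2ccc(OC)c(OC)c2)[C@@H]1COC | target

**Step count and risks**
Total step count: 6. Longest linear sequence: 6 (from methyl eugenol 1).

Steps most likely to fail:

1. Step 3 (the proposed new method; risks are low enantioselectivity for a substituent one CH2 away from the ring, and oxidation of the veratryl ring). The fallback uses known chemistry and sets out from veratraldehyde 6. Stobbe condensation with dimethyl succinate (NaOMe, MeOH, reflux) gives (E)-4-(3,4-dimethoxyphenyl)-3-(methoxycarbonyl)but-3-enoic acid F1. Asymmetric hydrogenation of its carboxylate with the antipode of [Rh(cod)(Et-DuPhos)]BF4 that delivers the S acid (H2, MeOH) gives (S)-4-(3,4-dimethoxyphenyl)-3-(methoxycarbonyl)butanoic acid F2. Chemoselective reduction of the ester in the potassium carboxylate with Ca(BH4)2 (EtOH) gives (S)-4-(3,4-dimethoxyphenyl)-3-(hydroxymethyl)butanoic acid F3, which lactonises on acidification (aqueous HCl). The fallback comes back to the route at lactone 5.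

2. Step 4 (risks are retro-aldol, or dehydration to the benzylidene lactone because THF tempers the acid in the one-pot closure). The fallback sets out from lactone 5. C-acylation of its lithium enolate (LiN(SiMe3)2, 2 equiv, THF, −78 °C) with 3,4-dimethoxybenzoyl chloride gives (3R,4S)-3-(3,4-dimethoxybenzoyl)-4-(3,4-dimethoxybenzyl)dihydrofuran-2(3H)-one F4. NaBH4 (MeOH, 0 °C) reduces the ketone to the carbinol epimers, so the fallback comes back to the route at aldol adduct 8. Compound 8 is then isolated and cyclised in CF3CO2H/CH2Cl2 free of THF to give 9.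

3. Step 1 (risk is acylation or oligomerisation of the electron-rich allylarene under the zinc/acid chloride conditions). The fallback sets out from methyl eugenol 1. A [2+2] cycloaddition with the keteniminium ion made from N,N-dimethylacetamide, (CF3SO2)2O and 2,4,6-collidine (ClCH2CH2Cl, 80 °C) gives N-[3-(3,4-dimethoxybenzyl)cyclobutylidene]-N-methylmethanaminium trifluoromethanesulfonate F5. Hydrolysis with aqueous NaHCO3 brings the fallback back to the route at cyclobutanone 3, avoiding zinc, chlorine and step 2.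

**Further compounds**
F1 | step 3 | (E)-4-(3,4-dimethoxyphenyl)-3-(methoxycarbonyl)but-3-enoic acid | COC(=O)/C(CC(=O)O)=C/c1ccc(OC)c(OC)c1
F2 | step 3 | (S)-4-(3,4-dimethoxyphenyl)-3-(methoxycarbonyl)butanoic acid | OC(=O)C[C@H](Cc1ccc(OC)c(OC)c1)C(=O)OC
F3 | step 3 | (S)-4-(3,4-dimethoxyphenyl)-3-(hydroxymethyl)butanoic acid | OC(=O)C[C@H](Cc1ccc(OC)c(OC)c1)CO
F4 | step 4 | (3R,4S)-3-(3,4-dimethoxybenzoyl)-4-(3,4-dimethoxybenzyl)dihydrofuran-2(3H)-one | O=C1OC[C@@H](Cc2ccc(OC)c(OC)c2)[C@@H]1C(=O)c1ccc(OC)c(OC)c1
F5 | step 1 | N-[3-(3,4-dimethoxybenzyl)cyclobutylidene]-N-methylmethanaminium trifluoromethanesulfonate | C[N+](C)=C1CC(Cc2ccc(OC)c(OC)c2)C1.[O-]S(=O)(=O)C(F)(F)F
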